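## The problem

The target is read as epigallocatechin-(4β→8)-epigallocatechin 3-O-gallate-(4β→8)-epigallocatechin: three (2R,3R)-flavan-3-ol units (top 2R,3R,4R; middle 2R,3R,4S; bottom 2R,3R) joined by two C4(sp3)–C8(sp2) bonds, with one galloyl ester on O3 of the middle unit. No ring has to be built, because rings A, B and C and the C2 and C3 stereocentres of every unit are present in commercial (−)-epigallocatechin; what must be made are the two interflavan bonds, and each creates a C4 stereocentre that must end trans to the oxygen on C3 and can be controlled by it. The middle unit is the real difficulty: it must be a nucleophile at C8 towards C4 of the top unit and an electrophile at C4 towards C8 of the bottom unit, while all three units carry the same phloroglucinol ring A with two nucleophilic positions (C6, C8) and the same oxidisable C4 methylene, so self-condensation, wrong sequence and over-extension are the default outcomes. The galloyl group cannot be placed after assembly, because the secondary hydroxyls of the top and middle units sit in nearly the same environment; it has to come in with its unit. The product has eighteen free phenols (three pyrogallol rings B, one galloyl ring, three rings A) that are air- and base-sensitive, an ester that will not survive strong base or organometallics, and two interflavan bonds that re-ionise at C4 in acid; the phenols must stay masked until a neutral last step. The feature the plan uses lies in ring C of the middle unit: C4 is a methylene benzylic to ring A (para to O7, ortho to O5 and O1), and its β-hydrogen is axial and antiperiplanar to the axial C3–O bond of the galloyl ester, so loss of hydride gives a cation that the ester carbonyl oxygen captures as a cis-fused 1,3-dioxolan-2-ylium ion on the α face. In the top–middle dimer this is the only C4 methylene (C4 of the top unit is a shielded methine with an equatorial hydrogen), so the middle unit can enter as a plain nucleophile and be switched to an electrophile afterwards by C–H abstraction alone.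

## Retrosynthesis

**9 ⇒ 8.** The eighteen phenolic O–H bonds are traced back to O–benzyl bonds. Benzyl ethers keep ring A electron-rich, which both the hydride abstraction at C4 and the nucleophilicity of C8 need. Acyl or silyl groups would drain ring A, and acetal groups would need acid for removal. Benzyl ethers fall in one neutral hydrogenolysis that leaves the ester and the interflavan bonds alone. 8 is no smaller than 9, but it is the form in which every bond construction can be run. The forward step must be complete and acid-free.

**8 ⇒ 6 + 2.** The bond C4(middle)–C8(bottom) is cut last. The other order (top–middle bond last) would need a dimeric nucleophile with three competing positions, used without excess against a monomeric electrophile that condenses with itself. Here the nucleophile is the monomer 2, which can be used in excess and recovered, and the electrophile is the chain end of 6. No leaving group is installed: DDQ removes hydride from the C4 methylene of the middle unit of 6 to give the ion pair 7, and C8 of 2 is then added in the same flask. The union is thus made from two C–H bonds. It asks for abstraction at the methylene and not at the interflavan methine, for survival of 7 until 2 is added, for attack by C8 (not C6) on the β face, and for no re-ionisation of the first interflavan bond.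

**6 ⇒ 5 + 4.** The bond C4(top)–C8(middle) is cut. The middle unit enters as 4, the perbenzyl ether of epigallocatechin gallate, acting only as a nucleophile; its C4–H bonds are the dormant electrophile. The top unit enters as the 4β-alkoxy ether 5. Both partners are monomers, so 4 can be used in excess to outrun self-condensation of 5. The forward reaction is a Lewis-acid-catalysed Friedel–Crafts alkylation with attack anti to the axial 3-hydroxyl.

**5 ⇒ 2.** The C4–O bond is cut. 2 carries no functionality at C4; the forward reaction is DDQ oxidation with 2-ethoxyethanol as trap, which places the alkoxy group trans to O3.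

**4 ⇒ 2 + 3.** The ester C–O bond at O3 is cut. The galloyl group is brought in already benzylated, as commercial 3,4,5-tris(benzyloxy)benzoic acid 3, and is attached to the only free hydroxyl of 2. This puts the ester on its unit before any interflavan bond exists, so no later choice between two similar secondary hydroxyls arises. The forward reaction is a carbodiimide esterification that does not touch C3.

**2 ⇒ 1.** The five phenolic O–benzyl bonds are cut, leading to commercial (−)-epigallocatechin 1. This one compound supplies every flavan carbon and all six C2/C3 stereocentres. Compound 2 serves three times: as precursor of the top unit, as the alcohol that becomes the middle unit, and as the bottom unit.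

## Roads not taken

Alternative 1: The most obvious route is iterative growth from the bottom with pre-activated monomers. The top–middle bond is cut last: 5 is coupled by Lewis acid with the dimeric nucleophile A2 (octa-O-benzyl-EGCG-(4β→8)-penta-O-benzyl-epigallocatechin). A2 comes from the pre-activated middle monomer A1 (4β-(2-ethoxyethoxy)-octa-O-benzyl-EGCG) and 2. The chemistry is the same Friedel–Crafts alkylation, but the roles are worse. A2 is too valuable to use in excess and has three nucleophilic positions (C8 and C6 of its upper unit, C6 of its lower unit). The monomeric electrophile 5 then condenses with itself unless a bromine cap is added. The middle unit must also be activated in a separate step before it has acted as a nucleophile. The chosen plan needs one step fewer, adds only monomers as nucleophiles, and makes the middle electrophile on the chain after its C8 has reacted.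

Alternative 2: Polarity-defined 1,2-addition. Both interflavan bonds are cut as aryllithium plus ketone: the C8-lithio arene from the 8-bromide A4 adds to the 4-ketone A3, and the tertiary benzylic alcohol is then deoxygenated. This is regiospecific and free of oligomers. Three points speak against it. Ionic reduction of the tertiary cation delivers hydride anti to O3 and so leaves the aryl group cis to O3 (the 4α series), the opposite of what the target needs. The galloyl ester cannot pass through the organolithium steps, so the three O3 positions would need orthogonal protection and a late, selective galloylation. Each unit would need bromination, oxidation to the ketone and silylation, roughly doubling the step count.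

Alternative 3: Enzymatic dearomatisation for the top unit. The top–middle bond is cut in water: the flat flavylium salt delphinidin chloride A5 is reduced by an anthocyanidin reductase (NADPH) to the 2,3-cis C4 electrophile, which is captured by C8 of the unprotected dimer A6 (EGCG-(4β→8)-epigallocatechin). This would build C2, C3 and C4 of the top unit from a flat ring without protecting groups. Against it: A6 offers three unprotected nucleophilic positions and nothing stops further chain growth. The main course of the enzyme is over-reduction to epigallocatechin, so the electrophile is a minor shunt. The configurational fidelity at C2/C3 depends on the enzyme. A6 would still have to be made by the protected chemistry, so nothing is saved over taking the stereocentres from 1.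

Key step: step 5

## Route

Step 1
Reactants: 1 (−)-epigallocatechin
Product: 2 penta-O-benzyl-epigallocatechin [(2R,3R)-5,7-bis(benzyloxy)-2-[3,4,5-tris(benzyloxy)phenyl]chroman-3-ol]
Conditions: BnBr (5.5 equiv), K2CO3 (6 equiv), n-Bu4NI (cat.), degassed DMF, −10 °C → rt, Ar, dark
Reagents that add atoms: benzyl bromide BrCc1ccccc1
Why: Williamson etherification of the five phenols; carbonate in DMF does not deprotonate the secondary 3-hydroxyl, so O3 stays free, and low temperature with exclusion of air protects the pyrogallol phenoxides and the C2 stereocentre until the phenols are capped.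

Step 2
Reactants: 2 penta-O-benzyl-epigallocatechin; 3 3,4,5-tris(benzyloxy)benzoic acid
Product: 4 octa-O-benzyl-EGCG [(2R,3R)-5,7-bis(benzyloxy)-2-[3,4,5-tris(benzyloxy)phenyl]chroman-3-yl 3,4,5-tris(benzyloxy)benzoate]
Conditions: 3 (1.5 equiv), DCC (1.6 equiv), DMAP (0.3 equiv), CH2Cl2, 0 °C → rt
Reagents that add atoms: none
Why: Steglich esterification of the axial secondary 3-hydroxyl with the benzylated gallic acid, the usual way to benzylated flavan-3-ol gallates; no bond to C3 is broken, so both stereocentres are retained.

Step 3
Reactants: 2 penta-O-benzyl-epigallocatechin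
Product: 5 4β-(2-ethoxyethoxy)-penta-O-benzyl-epigallocatechin [(2R,3R,4S); alkoxy group trans to the 3-hydroxyl]
Conditions: DDQ (2 equiv), HOCH2CH2OEt (10 equiv), CH2Cl2, rt
Reagents that add atoms: 2-ethoxyethanol CCOCCO
Why: DDQ benzylic oxidation by hydride abstraction from C4, a known reaction of benzylated flavan-3-ols; the ring A stabilised cation is trapped by the alcohol on the β face, anti to the axial 3-hydroxyl, which sets C4 (3,4-trans).

Step 4
Reactants: 5 4β-(2-ethoxyethoxy)-penta-O-benzyl-epigallocatechin; 4 octa-O-benzyl-EGCG
Product: 6 protected dimer penta-O-benzyl-epigallocatechin-(4β→8)-octa-O-benzyl-EGCG (upper unit 2R,3R,4R; lower unit 2R,3R)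
Conditions: 4 (4 equiv), TMSOTf (0.2 equiv), 4 Å MS, CH2Cl2, −78 °C; then Et3N, aq NaHCO3
Reagents that add atoms: none
Why: Lewis-acid-catalysed Friedel–Crafts alkylation of C8 of 4 by the C4 cation of 5, the standard interflavan coupling of benzylated flavans; attack on the β face anti to the axial 3-hydroxyl sets C4 of the top unit (4β), C8 is preferred over the doubly flanked C6, and the excess of 4 suppresses self-condensation of 5.

Step 5
Reactants: 6 protected dimer; 2 penta-O-benzyl-epigallocatechin
Product: 8 protected trimer penta-O-benzyl-epigallocatechin-(4β→8)-octa-O-benzyl-EGCG-(4β→8)-penta-O-benzyl-epigallocatechin, via dioxolenium ion pair 7 (not isolated)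
Conditions: DDQ (1.0 equiv), 4 Å MS, CH2Cl2, −20 → 0 °C, until the oxidant is consumed; then 2 (4 equiv), TMSOTf (0.3 equiv), −78 → −40 °C; Et3N
Reagents that add atoms: none
Why: Proposed new method: DDQ should abstract the axial H-4β of the middle ring C of 6, the only C4 methylene present (the C4–H of the top unit is an equatorial, shielded methine out of alignment with the π system of its ring A), and the resulting ring A stabilised cation is captured in the same event by the carbonyl oxygen of the 3-O-galloyl ester, which lies antiperiplanar to the departing hydride. This closes, by 5-exo attack of oxygen on C4, the transient cis-fused 1,3-dioxolan-2-ylium ring of ion pair 7 on the α face; no ring of the product is closed in this step. Because the oxidant is used up before 2 is added, the C4 methylene of 2 never meets DDQ, which is what makes a C–H/C–H union of two flavans chemoselective. On addition of 2 and catalytic TMSOTf the dioxolenium ion (or its covalent adduct with the hydroquinone anion, re-ionised by the acid) is opened at C4 by C8 of 2 from the β face, anti to the bridging oxygen, in a Friedel–Crafts alkylation that returns the galloyl ester. The new stereocentre, C4 of the middle unit (S, 3,4-trans), is thus controlled by C3 through the participating ester. The closest known reactions are the DDQ oxidation of benzylated flavan-3-ols at C4 in the presence of alcohols followed by Lewis-acid coupling of the 4-alkoxy ethers, acyl-participated 1,2-trans glycosylation, and DDQ-mediated cross-dehydrogenative coupling of benzylic ethers with arenes after pre-formation of the cation. The step needs methylene over methine selectivity (secured by alignment and shielding), C8 over C6 selectivity in 2 (C6 is flanked by two benzyloxy groups), and coupling faster than re-ionisation of the first interflavan bond (low temperature, catalytic acid, fourfold excess of 2).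

Step 6
Reactants: 8 protected trimer
Product: 9 epigallocatechin-(4β→8)-epigallocatechin 3-O-gallate-(4β→8)-epigallocatechin (CNP0278699.1)
Conditions: H2 (1 atm), Pd(OH)2/C, THF/MeOH/H2O (20:1:1), rt; filtration under Ar, lyophilisation, Sephadex LH-20
Reagents that add atoms: none
Why: Hydrogenolysis of the eighteen benzyl ethers under neutral conditions, the usual last step for benzylated proanthocyanidin gallates; the galloyl ester, the interflavan bonds and all eight stereocentres are not affected.

## Compound list

1 | (−)-epigallocatechin, (2R,3R) | Oc1cc(O)c2c(c1)O[C@H](c1cc(O)c(O)c(O)c1)[C@H](O)C2 | starting material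

2 | 5,7,3′,4′,5′-penta-O-benzyl-epigallocatechin, (2R,3R) | C(c5ccccc5)Oc1cc(OCc5ccccc5)c2c(c1)O[C@H](c1cc(OCc5ccccc5)c(OCc5ccccc5)c(OCc5ccccc5)c1)[C@H](O)C2 | intermediate

3 | 3,4,5-tris(benzyloxy)benzoic acid | OC(=O)c1cc(OCc2ccccc2)c(OCc2ccccc2)c(OCc2ccccc2)c1 | starting material

4 | octa-O-benzyl-EGCG, (2R,3R) | C(c5ccccc5)Oc1cc(OCc5ccccc5)c2c(c1)O[C@H](c1cc(OCc5ccccc5)c(OCc5ccccc5)c(OCc5ccccc5)c1)[C@H](OC(=O)c1cc(OCc5ccccc5)c(OCc5ccccc5)c(OCc5ccccc5)c1)C2 | intermediate

5 | 4β-(2-ethoxyethoxy)-5,7,3′,4′,5′-penta-O-benzyl-epigallocatechin, (2R,3R,4S) | CCOCCO[C@H]1c2c(OCc5ccccc5)cc(OCc5ccccc5)cc2O[C@H](c2cc(OCc5ccccc5)c(OCc5ccccc5)c(OCc5ccccc5)c2)[C@@H]1O | intermediate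

6 | penta-O-benzyl-epigallocatechin-(4β→8)-octa-O-benzyl-EGCG (upper unit 2R,3R,4R; lower unit 2R,3R) | O=C(O[C@@H]1Cc2c(OCc5ccccc5)cc(OCc5ccccc5)c([C@H]3c4c(OCc5ccccc5)cc(OCc5ccccc5)cc4O[C@H](c4cc(OCc5ccccc5)c(OCc5ccccc5)c(OCc5ccccc5)c4)[C@@H]3O)c2O[C@@H]1c1cc(OCc5ccccc5)c(OCc5ccccc5)c(OCc5ccccc5)c1)c1cc(OCc5ccccc5)c(OCc5ccccc5)c(OCc5ccccc5)c1 | intermediate

7 | ion pair of the 3,4-cis-fused 2-[3,4,5-tris(benzyloxy)phenyl]-1,3-dioxolan-2-ylium ion of the lower unit of 6 (both oxygens on the α face) with the 2,3-dichloro-5,6-dicyano-4-hydroxyphenolate anion | C1(=[O+][C@@H]2c3c(OCc5ccccc5)cc(OCc5ccccc5)c([C@H]4c6c(OCc5ccccc5)cc(OCc5ccccc5)cc6O[C@H](c6cc(OCc5ccccc5)c(OCc5ccccc5)c(OCc5ccccc5)c6)[C@@H]4O)c3O[C@H](c3cc(OCc5ccccc5)c(OCc5ccccc5)c(OCc5ccccc5)c3)[C@@H]2O1)c1cc(OCc5ccccc5)c(OCc5ccccc5)c(OCc5ccccc5)c1.[O-]c1c(Cl)c(Cl)c(O)c(C#N)c1C#N | intermediate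

8 | penta-O-benzyl-epigallocatechin-(4β→8)-octa-O-benzyl-EGCG-(4β→8)-penta-O-benzyl-epigallocatechin (octadeca-O-benzyl ether of 9; top 2R,3R,4R; middle 2R,3R,4S; bottom 2R,3R) | O=C(O[C@@H]1[C@@H](c2c(OCc5ccccc5)cc(OCc5ccccc5)c3c2O[C@H](c2cc(OCc5ccccc5)c(OCc5ccccc5)c(OCc5ccccc5)c2)[C@H](O)C3)c2c(OCc5ccccc5)cc(OCc5ccccc5)c([C@H]3c4c(OCc5ccccc5)cc(OCc5ccccc5)cc4O[C@H](c4cc(OCc5ccccc5)c(OCc5ccccc5)c(OCc5ccccc5)c4)[C@@H]3O)c2O[C@@H]1c1cc(OCc5ccccc5)c(OCc5ccccc5)c(OCc5ccccc5)c1)c1cc(OCc5ccccc5)c(OCc5ccccc5)c(OCc5ccccc5)c1 | intermediate

9 | epigallocatechin-(4β→8)-epigallocatechin 3-O-gallate-(4β→8)-epigallocatechin (top 2R,3R,4R; middle 2R,3R,4S; bottom 2R,3R) | O=C(O[C@@H]1[C@@H](c2c(O)cc(O)c3c2O[C@H](c2cc(O)c(O)c(O)c2)[C@H](O)C3)c2c(O)cc(O)c([C@H]3c4c(O)cc(O)cc4O[C@H](c4cc(O)c(O)c(O)c4)[C@@H]3O)c2O[C@@H]1c1cc(O)c(O)c(O)c1)c1cc(O)c(O)c(O)c1 | target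

## Step count and risks

Total steps: 6. Longest linear sequence: 5 steps (1 → 2 → 5 → 6 → 8 → 9); step 2 (2 + 3 → 4) is a side branch that joins at step 4.

**Step 5 (key step, proposed new method).** Without a trapping alcohol the cation of 7 may be intercepted by the free C8 of the top unit of a second molecule of 6 before 2 is added (self-condensation). Hydride abstraction may also occur at the interflavan methine or a second time at C4 (to the ketone level). Residual oxidant may oxidise 2, and the acid may re-ionise the first interflavan bond and scramble the chain. The fallback uses known chemistry and sets out from 6. DDQ oxidation in the presence of 2-ethoxyethanol gives the isolable 4β-(2-ethoxyethoxy) ether of the dimer F1, in which the alcohol outruns all other nucleophiles. F1 is then coupled with an excess of 2 under TMSOTf catalysis at −78 °C, where the same dioxolenium ion forms from the ether, and the route is rejoined at 8.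

**Step 4.** Self-condensation of 5 through its own free C8 may compete with capture by 4, and the acid may re-ionise the new bond. The fallback changes the approach to a temporary bromine cap and sets out from 2. N-bromosuccinimide in CH2Cl2 at low temperature should give 8-bromo-penta-O-benzyl-epigallocatechin F2. DDQ and 2-ethoxyethanol convert it into the capped electrophile 8-bromo-4β-(2-ethoxyethoxy)-penta-O-benzyl-epigallocatechin F3, which can no longer alkylate itself. Equimolar coupling with 4 gives the 8-bromo dimer F4, and the conditions of step 5 with 2 give the 8-bromo trimer F5. Hydrogenolysis over Pd(OH)2/C with Et3N removes the bromine together with the benzyl groups and rejoins the route at 9.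

**Step 1.** C-benzylation of ring A, autoxidation of the pyrogallol phenoxides and base-induced epimerisation at C2 may occur before all phenols are capped. The fallback sets out from 1. Peracetylation (Ac2O, pyridine) gives epigallocatechin hexaacetate F6. This is benzylated with in-situ deacetylation (BnBr, NaH, DMF, one equivalent of water per aryl acetate, 0 °C), so each phenoxide is set free only as fast as it is alkylated. The secondary acetate on O3 is cleaved much more slowly than the aryl acetates, so the product should be 3-O-acetyl-penta-O-benzyl-epigallocatechin F7. Methanolysis (K2CO3, MeOH/THF, rt) removes this last acetate, and the route is rejoined at 2.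

**Step 6.** Hydrogenolysis may stall at partly benzylated mixtures as the polar product leaves solution or fouls the catalyst, and the free polyphenol may decay by oxidation or acid-induced cleavage during isolation. The fallback sets out from 8. After hydrogenolysis and filtration under argon, the crude polyphenol is acetylated on the phenols only (Ac2O, aq NaHCO3, 0 °C, Schotten–Baumann conditions) to give the octadeca-O-acetate F8. F8 is purified on silica and deacetylated with hydrazine hydrate in MeOH at 0 °C, where aryl acetates cleave and the galloyl ester of the secondary alcohol does not. The route is rejoined at 9.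

## Further compounds

F1 | step 5 | penta-O-benzyl-epigallocatechin-(4β→8)-[4β-(2-ethoxyethoxy)-octa-O-benzyl-EGCG] | O=C(O[C@@H]1[C@@H](OCCOCC)c2c(OCc5ccccc5)cc(OCc5ccccc5)c([C@H]3c4c(OCc5ccccc5)cc(OCc5ccccc5)cc4O[C@H](c4cc(OCc5ccccc5)c(OCc5ccccc5)c(OCc5ccccc5)c4)[C@@H]3O)c2O[C@@H]1c1cc(OCc5ccccc5)c(OCc5ccccc5)c(OCc5ccccc5)c1)c1cc(OCc5ccccc5)c(OCc5ccccc5)c(OCc5ccccc5)c1

F2 | step 4 | 8-bromo-5,7,3′,4′,5′-penta-O-benzyl-epigallocatechin | Brc1c(OCc5ccccc5)cc(OCc5ccccc5)c2c1O[C@H](c1cc(OCc5ccccc5)c(OCc5ccccc5)c(OCc5ccccc5)c1)[C@H](O)C2

F3 | step 4 | 8-bromo-4β-(2-ethoxyethoxy)-5,7,3′,4′,5′-penta-O-benzyl-epigallocatechin | CCOCCO[C@H]1c2c(OCc5ccccc5)cc(OCc5ccccc5)c(Br)c2O[C@H](c2cc(OCc5ccccc5)c(OCc5ccccc5)c(OCc5ccccc5)c2)[C@@H]1O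

F4 | step 4 | 8-bromo-penta-O-benzyl-epigallocatechin-(4β→8)-octa-O-benzyl-EGCG | O=C(O[C@@H]1Cc2c(OCc5ccccc5)cc(OCc5ccccc5)c([C@H]3c4c(OCc5ccccc5)cc(OCc5ccccc5)c(Br)c4O[C@H](c4cc(OCc5ccccc5)c(OCc5ccccc5)c(OCc5ccccc5)c4)[C@@H]3O)c2O[C@@H]1c1cc(OCc5ccccc5)c(OCc5ccccc5)c(OCc5ccccc5)c1)c1cc(OCc5ccccc5)c(OCc5ccccc5)c(OCc5ccccc5)c1

F5 | step 4 | 8-bromo-penta-O-benzyl-epigallocatechin-(4β→8)-octa-O-benzyl-EGCG-(4β→8)-penta-O-benzyl-epigallocatechin | O=C(O[C@@H]1[C@@H](c2c(OCc5ccccc5)cc(OCc5ccccc5)c3c2O[C@H](c2cc(OCc5ccccc5)c(OCc5ccccc5)c(OCc5ccccc5)c2)[C@H](O)C3)c2c(OCc5ccccc5)cc(OCc5ccccc5)c([C@H]3c4c(OCc5ccccc5)cc(OCc5ccccc5)c(Br)c4O[C@H](c4cc(OCc5ccccc5)c(OCc5ccccc5)c(OCc5ccccc5)c4)[C@@H]3O)c2O[C@@H]1c1cc(OCc5ccccc5)c(OCc5ccccc5)c(OCc5ccccc5)c1)c1cc(OCc5ccccc5)c(OCc5ccccc5)c(OCc5ccccc5)c1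

F6 | step 1 | epigallocatechin hexaacetate | CC(=O)Oc1cc(OC(C)=O)c2c(c1)O[C@H](c1cc(OC(C)=O)c(OC(C)=O)c(OC(C)=O)c1)[C@H](OC(C)=O)C2

F7 | step 1 | 3-O-acetyl-5,7,3′,4′,5′-penta-O-benzyl-epigallocatechin | C(c5ccccc5)Oc1cc(OCc5ccccc5)c2c(c1)O[C@H](c1cc(OCc5ccccc5)c(OCc5ccccc5)c(OCc5ccccc5)c1)[C@H](OC(C)=O)C2

F8 | step 6 | octadeca-O-acetate of 9 (all eighteen phenols acetylated, both secondary hydroxyls free) | O=C(O[C@@H]1[C@@H](c2c(OC(C)=O)cc(OC(C)=O)c3c2O[C@H](c2cc(OC(C)=O)c(OC(C)=O)c(OC(C)=O)c2)[C@H](O)C3)c2c(OC(C)=O)cc(OC(C)=O)c([C@H]3c4c(OC(C)=O)cc(OC(C)=O)cc4O[C@H](c4cc(OC(C)=O)c(OC(C)=O)c(OC(C)=O)c4)[C@@H]3O)c2O[C@@H]1c1cc(OC(C)=O)c(OC(C)=O)c(OC(C)=O)c1)c1cc(OC(C)=O)c(OC(C)=O)c(OC(C)=O)c1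

A1 | alternative 1 | 4β-(2-ethoxyethoxy)-octa-O-benzyl-EGCG | O=C(O[C@@H]1[C@@H](OCCOCC)c2c(OCc5ccccc5)cc(OCc5ccccc5)cc2O[C@@H]1c1cc(OCc5ccccc5)c(OCc5ccccc5)c(OCc5ccccc5)c1)c1cc(OCc5ccccc5)c(OCc5ccccc5)c(OCc5ccccc5)c1

A2 | alternative 1 | octa-O-benzyl-EGCG-(4β→8)-penta-O-benzyl-epigallocatechin | O=C(O[C@@H]1[C@@H](c2c(OCc5ccccc5)cc(OCc5ccccc5)c3c2O[C@H](c2cc(OCc5ccccc5)c(OCc5ccccc5)c(OCc5ccccc5)c2)[C@H](O)C3)c2c(OCc5ccccc5)cc(OCc5ccccc5)cc2O[C@@H]1c1cc(OCc5ccccc5)c(OCc5ccccc5)c(OCc5ccccc5)c1)c1cc(OCc5ccccc5)c(OCc5ccccc5)c(OCc5ccccc5)c1

A3 | alternative 2 | 4-oxo-3-O-(tert-butyldimethylsilyl)-5,7,3′,4′,5′-penta-O-benzyl-epigallocatechin | O=C1c2c(OCc5ccccc5)cc(OCc5ccccc5)cc2O[C@H](c2cc(OCc5ccccc5)c(OCc5ccccc5)c(OCc5ccccc5)c2)[C@@H]1O[Si](C)(C)C(C)(C)C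

A4 | alternative 2 | 8-bromo-3-O-(tert-butyldimethylsilyl)-5,7,3′,4′,5′-penta-O-benzyl-epigallocatechin | Brc1c(OCc5ccccc5)cc(OCc5ccccc5)c2c1O[C@H](c1cc(OCc5ccccc5)c(OCc5ccccc5)c(OCc5ccccc5)c1)[C@H](O[Si](C)(C)C(C)(C)C)C2

A5 | alternative 3 | delphinidin chloride | [Cl-].Oc1cc(O)c2cc(O)c(-c3cc(O)c(O)c(O)c3)[o+]c2c1

A6 | alternative 3 | epigallocatechin 3-O-gallate-(4β→8)-epigallocatechin | O=C(O[C@@H]1[C@@H](c2c(O)cc(O)c3c2O[C@H](c2cc(O)c(O)c(O)c2)[C@H](O)C3)c2c(O)cc(O)cc2O[C@@H]1c1cc(O)c(O)c(O)c1)c1cc(O)c(O)c(O)c1
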